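**Plan**

- Guaiane locants are used throughout: ring of five C1–C5 (C3=C4, methyl on C4), ring of seven C1, C5–C10 (C1=C10, methyl on C10, isopropyl on C7, ester oxygen on C8).
- Enabling feature: C7–C8(O)–C9–C10 is the carbon chain of malic acid, and the ring alkene C1=C10 beside the C5 stereocentre in the seven-membered ring is the cyclohept-4-enone pattern a Claisen shift leaves once C7 is a carbonyl.
- Cuts: the vanillate C–O bond; C4–CH3; C7–isopropyl; C5–C6 with O–C10 rejoined (back to a 2-methylene-oxolane); C6=C7 (lactone methylenation); C10–CH3 and C10–C1 at the distal carboxyl of malic acid.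
- Forward: the five-membered carbocycle (from cyclopentane-1,3-dione) is joined to C10, methyl addition closes the lactone, methylenation and ring expansion build the seven-membered ring, then isopropyl, C4 methyl and the ester follow.
- Stereochemistry: C8 from (S)-malic acid; C10 by chelate-controlled methyl addition; C5 by chair-like chirality transfer from C10 in the ring expansion; C7 by hydrogenation directed by the C8 hydroxyl.

Key step: step 9

Remark on the chemistry: the two C10 epimers of lactone 11 are assumed to be separable by chromatography, so only the (5R) epimer is carried forward.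

**Route**

Step 1
Reactants: 1 (S)-malic acid
Product: 2 2-[(4S)-2,2-dimethyl-5-oxo-1,3-dioxolan-4-yl]acetic acid
Conditions: Me2C(OMe)2, PPTS (cat.), rt
Reagents that add atoms: 2,2-dimethoxypropane, COC(C)(C)OC
Why: Acid-catalysed acetal exchange ties the α-hydroxy acid unit (C7, C8) into the five-membered dioxolanone faster than the six-membered alternative through the C10 carboxyl, which stays free, and C8 is not touched.

Step 2
Reactants: 2 2-[(4S)-2,2-dimethyl-5-oxo-1,3-dioxolan-4-yl]acetic acid
Product: 3 2-[(4S)-2,2-dimethyl-5-oxo-1,3-dioxolan-4-yl]acetyl chloride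
Conditions: (COCl)2, DMF (cat.), CH2Cl2, 0 °C to rt; evaporated and used crude
Reagents that add atoms: oxalyl chloride, O=C(Cl)C(=O)Cl
Why: Acid chloride formation through the chloroiminium species from DMF is neutral enough to leave the dioxolanone intact.

Step 3
Reactants: 4 cyclopentane-1,3-dione
Product: 5 3-bromocyclopent-2-en-1-one
Conditions: PPh3, Br2, Et3N, CH2Cl2, 0 °C to rt
Reagents that add atoms: bromine, BrBr
Why: The enol of the 1,3-diketone is activated by Ph3PBr2 as an oxyphosphonium salt and bromide replaces Ph3PO by addition–elimination, the standard route from β-diketones to β-bromo enones.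

Step 4
Reactants: 5 3-bromocyclopent-2-en-1-one
Product: 6 7-bromo-1,4-dioxaspiro[4.4]non-6-ene
Conditions: Me3SiOCH2CH2OSiMe3, Me3SiOTf (cat.), CH2Cl2, −78 to −20 °C; pyridine quench
Reagents that add atoms: 1,2-bis(trimethylsilyloxy)ethane, C[Si](C)(C)OCCO[Si](C)(C)C
Why: Aprotic silyl triflate-catalysed ketalisation (Noyori conditions) protects the carbonyl without free glycol or protic acid, so the vinylogous acyl bromide should not be displaced and the alkene should not migrate.

Step 5
Reactants: 6 7-bromo-1,4-dioxaspiro[4.4]non-6-ene; 3 2-[(4S)-2,2-dimethyl-5-oxo-1,3-dioxolan-4-yl]acetyl chloride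
Product: 9 (5S)-5-[2-(1,4-dioxaspiro[4.4]non-6-en-7-yl)-2-oxoethyl]-2,2-dimethyl-1,3-dioxolan-4-one, via vinyllithium 7 (not isolated), via vinylzinc chloride 8 (not isolated)
Conditions: t-BuLi (2 equiv), THF, −78 °C; ZnCl2, −78 to 0 °C; then 3, Pd(PPh3)4 (5 mol %), THF, 0 °C to rt
Reagents that add atoms: none
Why: Bromine–lithium exchange, transmetallation to zinc and Negishi acylation (zerovalent palladium inserts into the C–Cl bond of the acid chloride) form the C10–C1 bond, and the organozinc is too unreactive to attack the dioxolanone or the ketone product.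

Step 6
Reactants: 9 (5S)-5-[2-(1,4-dioxaspiro[4.4]non-6-en-7-yl)-2-oxoethyl]-2,2-dimethyl-1,3-dioxolan-4-one
Product: 11 (3S,5R)-3-hydroxy-5-methyl-5-(1,4-dioxaspiro[4.4]non-6-en-7-yl)oxolan-2-one, via bromomagnesium alkoxide 10 (not isolated)
Conditions: MeMgBr (1.1 equiv), CH2Cl2, −78 °C, then 0 °C; aq. NH4Cl
Reagents that add atoms: methylmagnesium bromide, C[Mg]Br
Why: 1,2-Grignard addition to the C10 ketone is followed by 5-exo-trig attack of the tertiary alkoxide on the activated dioxolanone carbonyl with loss of acetone, and C10 should be set by 1,3-induction from C8, since magnesium bridging the ketone oxygen and the C8 ring oxygen in a six-membered chelate exposes the face away from C7, which after lactonisation puts methyl cis and the cyclopentenyl group trans to the C8 hydroxyl.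

Step 7
Reactants: 11 (3S,5R)-3-hydroxy-5-methyl-5-(1,4-dioxaspiro[4.4]non-6-en-7-yl)oxolan-2-one
Product: 12 (3S,5R)-3-[(tert-butyldimethylsilyl)oxy]-5-methyl-5-(1,4-dioxaspiro[4.4]non-6-en-7-yl)oxolan-2-one
Conditions: t-BuMe2SiCl, imidazole, DMF, rt
Reagents that add atoms: tert-butyldimethylsilyl chloride, CC(C)(C)[Si](C)(C)Cl
Why: Standard silylation of the secondary alcohol masks the C8 hydroxyl before the titanium reagent and places a bulky group on the ring face opposite the cyclopentenyl group.

Step 8
Reactants: 12 (3S,5R)-3-[(tert-butyldimethylsilyl)oxy]-5-methyl-5-(1,4-dioxaspiro[4.4]non-6-en-7-yl)oxolan-2-one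
Product: 13 tert-butyl(dimethyl){[(3S,5R)-5-methyl-2-methylidene-5-(1,4-dioxaspiro[4.4]non-6-en-7-yl)oxolan-3-yl]oxy}silane
Conditions: Cp2TiMe2 (2.5 equiv), toluene, 70 °C, dark; filtration through basic alumina
Reagents that add atoms: dimethyltitanocene, C[Ti](C)(C1C=CC=C1)C1C=CC=C1
Why: Petasis methylenation (Cp2Ti=CH2 formed on heating adds to the lactone carbonyl and cycloreverts) supplies C6 as the exocyclic enol ether under non-basic conditions that should not epimerise C8, at a temperature well below that of the sigmatropic shift.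

Step 9
Reactants: 13 tert-butyl(dimethyl){[(3S,5R)-5-methyl-2-methylidene-5-(1,4-dioxaspiro[4.4]non-6-en-7-yl)oxolan-3-yl]oxy}silane
Product: 14 (5S,8S)-8-(tert-butyldimethylsilyloxy)-4,4-(ethylenedioxy)-10-methylbicyclo[5.3.0]dec-1(10)-en-7-one
Conditions: toluene (0.02 M), Et3N (1 vol %), base-washed sealed tube, 170 °C
Reagents that add atoms: none
Why: Heating should drive the concerted [3,3]-sigmatropic shift of the allyl vinyl ether C6=C7–O–C10–C1=C5, in which O–C10 breaks as C5–C6 forms, C7 becomes the ketone and C1=C10 the tetrasubstituted ring alkene. The closest known reaction type is the thermal Claisen ring expansion of 2-methylene-5-vinyltetrahydrofurans to cyclohept-4-enones. The seven-membered ring closes by two-carbon enlargement of the oxolane: the cyclopentenyl group folds over the ring face it occupies and C5 bonds to the exocyclic methylene carbon through a bridged, bicyclo[3.2.1]-like chair array. The only new stereocentre, C5, is fixed by chirality transfer from quaternary C10, which holds the cyclopentenyl group on the face opposite the C8 silyloxy group, together with the chair geometry, in which H5 points inward toward H8 and so ends trans to the C8 oxygen. The step needs chair over boat selectivity and survival of the acid-labile exocyclic enol ether; the outward, pseudo-equatorial silyloxy group leaves the chair array unhindered, the quaternary allylic C10 weakens the breaking C–O bond, and base-washed glass and triethylamine should suppress isomerisation to the endocyclic enol ether.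

Step 10
Reactants: 14 (5S,8S)-8-(tert-butyldimethylsilyloxy)-4,4-(ethylenedioxy)-10-methylbicyclo[5.3.0]dec-1(10)-en-7-one
Product: 16 (5S,8S)-8-(tert-butyldimethylsilyloxy)-4,4-(ethylenedioxy)-10-methylbicyclo[5.3.0]deca-1(10),6-dien-7-yl trifluoromethanesulfonate, via potassium enolate 15 (not isolated)
Conditions: KN(SiMe3)2 (1.1 equiv), THF, −78 °C; PhNTf2, −78 to 0 °C
Reagents that add atoms: N-phenylbis(trifluoromethanesulfonimide), O=S(=O)(N(c1ccccc1)S(=O)(=O)C(F)(F)F)C(F)(F)F
Why: Kinetic deprotonation by the bulky amide should take a C6 methylene proton rather than the hindered C8–H beside the silyloxy group, and O-sulfonylation of the C6=C7 enolate then gives the enol triflate with C8 unchanged.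

Step 11
Reactants: 16 (5S,8S)-8-(tert-butyldimethylsilyloxy)-4,4-(ethylenedioxy)-10-methylbicyclo[5.3.0]deca-1(10),6-dien-7-yl trifluoromethanesulfonate
Product: 17 tert-butyl{[(5S,8S)-4,4-(ethylenedioxy)-7-isopropyl-10-methylbicyclo[5.3.0]deca-1(10),6-dien-8-yl]oxy}dimethylsilane
Conditions: i-PrMgCl (1.5 equiv), Fe(acac)3 (5 mol %), THF/NMP, −30 °C
Reagents that add atoms: isopropylmagnesium chloride, CC(C)[Mg]Cl
Why: Iron-catalysed cross-coupling of an alkenyl triflate with an alkyl Grignard reagent forms the C7–isopropyl bond at low temperature, where coupling should outrun β-hydride loss from the secondary alkyl group and the ketal and silyl ether are inert.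

Step 12
Reactants: 17 tert-butyl{[(5S,8S)-4,4-(ethylenedioxy)-7-isopropyl-10-methylbicyclo[5.3.0]deca-1(10),6-dien-8-yl]oxy}dimethylsilane
Product: 18 (5S,8S)-4,4-(ethylenedioxy)-7-isopropyl-10-methylbicyclo[5.3.0]deca-1(10),6-dien-8-ol
Conditions: Bu4NF, THF, 0 °C to rt
Reagents that add atoms: none
Why: Fluoride cleavage of the Si–O bond frees the allylic C8 hydroxyl needed as a directing group, and the skipped diene and ketal do not react with fluoride.

Step 13
Reactants: 18 (5S,8S)-4,4-(ethylenedioxy)-7-isopropyl-10-methylbicyclo[5.3.0]deca-1(10),6-dien-8-ol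
Product: 19 (5S,7R,8S)-4,4-(ethylenedioxy)-7-isopropyl-10-methylbicyclo[5.3.0]dec-1(10)-en-8-ol
Conditions: H2 (1 atm), [Ir(cod)(PCy3)(py)]PF6 (3 mol %), CH2Cl2, 0 °C; stopped after one equivalent of H2
Reagents that add atoms: none
Why: In this hydroxyl-directed homogeneous hydrogenation the cationic iridium catalyst binds the C8 hydroxyl and delivers both hydrogens to C6=C7 from that face, so H7 should end cis to the C8 oxygen and the isopropyl group trans (7R), while the tetrasubstituted C1=C10 alkene should react far more slowly.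

Step 14
Reactants: 19 (5S,7R,8S)-4,4-(ethylenedioxy)-7-isopropyl-10-methylbicyclo[5.3.0]dec-1(10)-en-8-ol
Product: 20 (5S,7R,8S)-8-hydroxy-7-isopropyl-10-methylbicyclo[5.3.0]dec-1(10)-en-4-one
Conditions: PPTS (0.2 equiv), acetone/H2O 9:1, rt
Reagents that add atoms: water, O
Why: Weakly acidic ketal hydrolysis frees the C4 ketone, and the mild acid is chosen so that the β,γ-unsaturated ketone should neither enolise toward C5 and slip into conjugation nor epimerise.

Step 15
Reactants: 20 (5S,7R,8S)-8-hydroxy-7-isopropyl-10-methylbicyclo[5.3.0]dec-1(10)-en-4-one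
Product: 21 (E)-2,4,6-triisopropylbenzenesulfonylhydrazone of 20
Conditions: 2,4,6-(i-Pr)3C6H2SO2NHNH2 (1.1 equiv), THF, rt
Reagents that add atoms: 2,4,6-triisopropylbenzenesulfonyl hydrazide, CC(C)c1cc(C(C)C)c(S(=O)(=O)NN)c(C(C)C)c1
Why: Condensation without added acid should give the hydrazone with the sulfonamide nitrogen on the side of the less substituted α-carbon C3, the geometry that controls the regiochemistry of the next step.

Step 16
Reactants: 21 (E)-2,4,6-triisopropylbenzenesulfonylhydrazone of 20
Product: 23 (5R,7R,8S)-guaia-1(10),3-dien-8-ol, via dilithio vinyl alkoxide 22 (not isolated)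
Conditions: n-BuLi (3.3 equiv), THF, −78 to 0 °C; recooled to −78 °C; MeI; aq. NH4Cl at −78 °C
Reagents that add atoms: iodomethane, CI
Why: In this Shapiro reaction with alkylative trapping, N–H and O–H are deprotonated first, the third equivalent removes the C3 proton syn to the sulfonamide nitrogen, loss of sulfinate and N2 gives the C4 vinyllithium with the alkene fixed at C3=C4, and MeI methylates C4 at −78 °C where the lithium alkoxide should not be alkylated, so C5 sees neither a cation nor an enolate.

Step 17
Reactants: 24 vanillic acid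
Product: 25 4-acetoxy-3-methoxybenzoic acid
Conditions: Ac2O, pyridine, rt; then H2O
Reagents that add atoms: acetic anhydride, CC(=O)OC(C)=O
Why: O-Acetylation masks the phenol so the acid can be activated without self-acylation, and the aqueous work-up hydrolyses any mixed anhydride.

Step 18
Reactants: 23 (5R,7R,8S)-guaia-1(10),3-dien-8-ol; 25 4-acetoxy-3-methoxybenzoic acid
Product: 26 (5R,7R,8S)-guaia-1(10),3-dien-8-yl 4-acetoxy-3-methoxybenzoate
Conditions: DCC, DMAP (cat.), CH2Cl2, 0 °C to rt
Reagents that add atoms: none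
Why: Steglich esterification transfers the acyl group to the C8 oxygen through the acylpyridinium ion with retention at C8, under neutral conditions that the skipped diene tolerates.

Step 19
Reactants: 26 (5R,7R,8S)-guaia-1(10),3-dien-8-yl 4-acetoxy-3-methoxybenzoate
Product: 27 (5R,7R,8S)-guaia-1(10),3-dien-8-yl 4-hydroxy-3-methoxybenzoate (CNP0156298.2)
Conditions: pyrrolidine (3 equiv), CH2Cl2, 0 °C
Reagents that add atoms: none
Why: Aminolysis of the aryl acetate, far more electrophilic than the hindered secondary alkyl benzoate, should free the phenol without touching the C8 ester or the acid-sensitive diene.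

**Compound list**

1 | (S)-malic acid | OC(=O)C[C@H](O)C(=O)O | starting material
2 | 2-[(4S)-2,2-dimethyl-5-oxo-1,3-dioxolan-4-yl]acetic acid | CC1(C)OC(=O)[C@H](CC(=O)O)O1 | intermediate
3 | 2-[(4S)-2,2-dimethyl-5-oxo-1,3-dioxolan-4-yl]acetyl chloride | CC1(C)OC(=O)[C@H](CC(=O)Cl)O1 | intermediate
4 | cyclopentane-1,3-dione | O=C1CCC(=O)C1 | starting material
5 | 3-bromocyclopent-2-en-1-one | O=C1C=C(Br)CC1 | intermediate
6 | 7-bromo-1,4-dioxaspiro[4.4]non-6-ene | BrC1=CC2(CC1)OCCO2 | intermediate
7 | 7-lithio-1,4-dioxaspiro[4.4]non-6-ene (vinyllithium) | [Li]C1=CC2(CC1)OCCO2 | intermediate (not isolated)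
8 | chloro(1,4-dioxaspiro[4.4]non-6-en-7-yl)zinc (vinylzinc chloride) | Cl[Zn]C1=CC2(CC1)OCCO2 | intermediate (not isolated)
9 | (5S)-5-[2-(1,4-dioxaspiro[4.4]non-6-en-7-yl)-2-oxoethyl]-2,2-dimethyl-1,3-dioxolan-4-one | CC1(C)OC(=O)[C@H](CC(=O)C2=CC3(CC2)OCCO3)O1 | intermediate
10 | bromomagnesium alkoxide of the C10 methyl carbinol, dioxolanone intact (10R) | CC1(C)OC(=O)[C@H](C[C@@](C)(O[Mg]Br)C2=CC3(CC2)OCCO3)O1 | intermediate (not isolated)
11 | (3S,5R)-3-hydroxy-5-methyl-5-(1,4-dioxaspiro[4.4]non-6-en-7-yl)oxolan-2-one | O=C1O[C@@](C)(C2=CC3(OCCO3)CC2)C[C@@H]1O | intermediate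
12 | (3S,5R)-3-[(tert-butyldimethylsilyl)oxy]-5-methyl-5-(1,4-dioxaspiro[4.4]non-6-en-7-yl)oxolan-2-one | O=C1O[C@@](C)(C2=CC3(OCCO3)CC2)C[C@@H]1O[Si](C)(C)C(C)(C)C | intermediate
13 | tert-butyl(dimethyl){[(3S,5R)-5-methyl-2-methylidene-5-(1,4-dioxaspiro[4.4]non-6-en-7-yl)oxolan-3-yl]oxy}silane | C=C1O[C@@](C)(C2=CC3(OCCO3)CC2)C[C@@H]1O[Si](C)(C)C(C)(C)C | intermediate
14 | (5S,8S)-8-(tert-butyldimethylsilyloxy)-4,4-(ethylenedioxy)-10-methylbicyclo[5.3.0]dec-1(10)-en-7-one | O=C1C[C@H]2C(CCC23OCCO3)=C(C)C[C@@H]1O[Si](C)(C)C(C)(C)C | intermediate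
15 | potassium C6=C7 enolate of 14 | [K+].[O-]C1=C[C@H]2C(CCC23OCCO3)=C(C)C[C@@H]1O[Si](C)(C)C(C)(C)C | intermediate (not isolated)
16 | (5S,8S)-8-(tert-butyldimethylsilyloxy)-4,4-(ethylenedioxy)-10-methylbicyclo[5.3.0]deca-1(10),6-dien-7-yl trifluoromethanesulfonate | O=S(=O)(OC1=C[C@H]2C(CCC23OCCO3)=C(C)C[C@@H]1O[Si](C)(C)C(C)(C)C)C(F)(F)F | intermediate
17 | tert-butyl{[(5S,8S)-4,4-(ethylenedioxy)-7-isopropyl-10-methylbicyclo[5.3.0]deca-1(10),6-dien-8-yl]oxy}dimethylsilane | CC(C)C1=C[C@H]2C(CCC23OCCO3)=C(C)C[C@@H]1O[Si](C)(C)C(C)(C)C | intermediate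
18 | (5S,8S)-4,4-(ethylenedioxy)-7-isopropyl-10-methylbicyclo[5.3.0]deca-1(10),6-dien-8-ol | CC(C)C1=C[C@H]2C(CCC23OCCO3)=C(C)C[C@@H]1O | intermediate
19 | (5S,7R,8S)-4,4-(ethylenedioxy)-7-isopropyl-10-methylbicyclo[5.3.0]dec-1(10)-en-8-ol | O[C@H]1CC(C)=C2CCC3(OCCO3)[C@H]2C[C@@H]1C(C)C | intermediate
20 | (5S,7R,8S)-8-hydroxy-7-isopropyl-10-methylbicyclo[5.3.0]dec-1(10)-en-4-one | O[C@H]1CC(C)=C2CCC(=O)[C@H]2C[C@@H]1C(C)C | intermediate
21 | (E)-2,4,6-triisopropylbenzenesulfonylhydrazone of 20 | O[C@H]1CC(C)=C2CC/C(=N\NS(=O)(=O)c3c(C(C)C)cc(C(C)C)cc3C(C)C)[C@H]2C[C@@H]1C(C)C | intermediate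
22 | C4-lithio guaia-1(10),3-diene C8 lithium alkoxide (dilithio vinyl alkoxide) | [Li]O[C@H]1CC(C)=C2CC=C([Li])[C@H]2C[C@@H]1C(C)C | intermediate (not isolated)
23 | (5R,7R,8S)-guaia-1(10),3-dien-8-ol | O[C@H]1CC(C)=C2CC=C(C)[C@H]2C[C@@H]1C(C)C | intermediate
24 | vanillic acid | COc1cc(C(=O)O)ccc1O | starting material
25 | 4-acetoxy-3-methoxybenzoic acid | COc1cc(C(=O)O)ccc1OC(C)=O | intermediate
26 | (5R,7R,8S)-guaia-1(10),3-dien-8-yl 4-acetoxy-3-methoxybenzoate | COc1cc(C(=O)O[C@H]2CC(C)=C3CC=C(C)[C@H]3C[C@@H]2C(C)C)ccc1OC(C)=O | intermediate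
27 | (5R,7R,8S)-guaia-1(10),3-dien-8-yl 4-hydroxy-3-methoxybenzoate (CNP0156298.2) | COc1cc(C(=O)O[C@H]2CC(C)=C3CC=C(C)[C@H]3C[C@@H]2C(C)C)ccc1O | target

**Summary**

Total step count: 19. Longest linear sequence: 16 steps (steps 1, 2, 5–16, 18, 19; the branch from cyclopentane-1,3-dione through steps 3 and 4 is equally long).

Steps most likely to fail:

1. Step 9. The shift may pass partly through the boat-like array, which would erode facial selectivity at C5. The exocyclic enol ether may also isomerise or the material may decompose at 170 °C before it rearranges. The fallback leaves from 13 and uses i-Bu3Al in CH2Cl2 from −78 °C. This promotes the same oxygen-to-carbon shift at low temperature, after which the aluminium alkyl reduces the new carbonyl by hydride transfer. The product would be the C7 alcohol, (5S,8S)-8-(tert-butyldimethylsilyloxy)-4,4-(ethylenedioxy)-10-methylbicyclo[5.3.0]dec-1(10)-en-7-ol F1, as a mixture of C7 epimers. Oxidation with Dess–Martin periodinane (NaHCO3, CH2Cl2) would converge both epimers on 14, where the route is rejoined.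

2. Step 6. The 1,3-induction may be weak or run opposite to the chelate model, giving poor facial selectivity at C10. Enolisation toward C9 with β-elimination of the C8 oxygen could also compete. The fallback introduces the two C10 substituents in the reverse order, which inverts the outcome for a given facial preference, so it answers a reversed bias; if the bias is merely weak, separation at 11 remains the remedy. It leaves from 3: Me2CuLi (Et2O, −78 °C) would give the methyl ketone (5S)-2,2-dimethyl-5-(2-oxopropyl)-1,3-dioxolan-4-one F2. Lithium reagent 7 is transmetallated with CeCl3 to the weakly basic dichloro(1,4-dioxaspiro[4.4]non-6-en-7-yl)cerium F3. Addition of F3 to F2 at −78 °C, followed by the same alkoxide lactonisation, returns the route to 11.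

3. Step 16. The third deprotonation may occur at C5 instead of C3, the vinyllithium may be protonated before it is methylated, or the alkoxide may be O-methylated. The fallback leaves from 20: MeCeCl2 (from MeLi and CeCl3, THF, −78 °C) should add methyl to C4 from the face of H5 to give (4R,5S,7R,8S)-7-isopropyl-4,10-dimethylbicyclo[5.3.0]dec-1(10)-ene-4,8-diol F4. DCC and DMAP with acid 25 should acylate only the secondary C8 hydroxyl to give (4R,5S,7R,8S)-4-hydroxy-7-isopropyl-4,10-dimethylbicyclo[5.3.0]dec-1(10)-en-8-yl 4-acetoxy-3-methoxybenzoate F5. Burgess reagent (benzene, 50 °C) then removes the tertiary hydroxyl by syn elimination toward C3, H5 being anti to the leaving group, and the route is rejoined at 26.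

**Further compounds**

F1 | step 9 | (5S,8S)-8-(tert-butyldimethylsilyloxy)-4,4-(ethylenedioxy)-10-methylbicyclo[5.3.0]dec-1(10)-en-7-ol (C7 epimers) | OC1C[C@H]2C(CCC23OCCO3)=C(C)C[C@@H]1O[Si](C)(C)C(C)(C)C
F2 | step 6 | (5S)-2,2-dimethyl-5-(2-oxopropyl)-1,3-dioxolan-4-one | CC1(C)OC(=O)[C@H](CC(C)=O)O1
F3 | step 6 | dichloro(1,4-dioxaspiro[4.4]non-6-en-7-yl)cerium | Cl[Ce](Cl)C1=CC2(CC1)OCCO2
F4 | step 16 | (4R,5S,7R,8S)-7-isopropyl-4,10-dimethylbicyclo[5.3.0]dec-1(10)-ene-4,8-diol | O[C@H]1CC(C)=C2CC[C@@](C)(O)[C@H]2C[C@@H]1C(C)C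
F5 | step 16 | (4R,5S,7R,8S)-4-hydroxy-7-isopropyl-4,10-dimethylbicyclo[5.3.0]dec-1(10)-en-8-yl 4-acetoxy-3-methoxybenzoate | COc1cc(C(=O)O[C@H]2CC(C)=C3CC[C@@](C)(O)[C@H]3C[C@@H]2C(C)C)ccc1OC(C)=O
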